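**Plan**

- Ring numbering of the target: C1 = C(OH)CH2OBz, C2 = CH(OH) next to C3 = CH(OBz), C4 and C5 = CH2, C6 = the other CH(OH).
- Enabling feature: C1 sits between two carbinol carbons (C2, C6), so the ring is a masked 2-acyl-cyclohexane-1,3-dione. With the exocyclic carbon at the ester level, C5–C6–C1 is an acetoacetate (C5 its γ-carbon, C1 its α-carbon) and C4–C3–C2 is a 2-oxyacrylate (C4 its β-carbon, C2 its carboxyl carbon).
- Retrosynthesis: functional-group changes lead back to a 3-hydroxy-2,6-dioxo ester, which is cut at C4–C5 (Michael) and C1–C2 (Dieckmann) in one [3+3] event between the acetoacetate dianion and a chiral 5-methylene-1,3-dioxolan-4-one.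
- Forward: the auxiliary is made from (R)-lactic acid (steps 1–2), step 3 closes the only carbocycle, then C1 hydroxylation, C3 benzoylation, reduction of both ketones, ester reduction and primary benzoylation.
- Stereochemistry: C3 comes from the tert-butyl acetal centre (bought with (R)-lactic acid) through face-selective protonation in the key step; C1 is relayed from C3 by hydroxyl-directed oxidation; C2 and C6 are relayed together from C1 by directed hydride delivery.

Key step: step 3

Remark on the chemistry: compound 10 is written as one enol tautomer; its tautomers interconvert and all react through C1. Locants in the Why lines are those of the target ring defined above; compound names carry their own locants.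

**Step 1**
Reactants: 1 (R)-lactic acid; 2 pivalaldehyde
Product: 3 (2R,5R)-2-tert-butyl-5-methyl-1,3-dioxolan-4-one
Conditions: TsOH·H2O (cat.), pentane, reflux, azeotropic removal of water; crystallisation from pentane/Et2O at −78 °C
Reagents that add atoms: none
Why: Acid-catalysed acetalisation of the α-hydroxy acid should give mainly the cis-dioxolanone, the lactate centre fixing the new acetal centre (tert-butyl cis to methyl), and crystallisation removes the trans isomer.

**Step 2**
Reactants: 3 (2R,5R)-2-tert-butyl-5-methyl-1,3-dioxolan-4-one
Product: 5 (2R)-2-tert-butyl-5-methylidene-1,3-dioxolan-4-one, via bromide 4 (not isolated)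
Conditions: NBS, AIBN (cat.), PhCF3, reflux; filtration; Et3N, Et2O, 0 °C → rt
Reagents that add atoms: none
Why: Wohl–Ziegler bromination at the captodative ring C–H followed by elimination of HBr from the tertiary bromide should give the exocyclic alkene, the acetal carbon being untouched and now the only stereocentre.

**Step 3**
Reactants: 5 (2R)-2-tert-butyl-5-methylidene-1,3-dioxolan-4-one; 6 methyl acetoacetate
Product: 10 methyl (5R)-2,5-dihydroxy-6-oxocyclohex-1-ene-1-carboxylate, via dianion 7 (not isolated), via bis-enolate 8 (not isolated), via cis-adduct enolate 9 (not isolated)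
Conditions: 6 (1.3 equiv), NaH, THF, 0 °C; n-BuLi, 0 °C; cool to −78 °C, slow addition of 5; 2,6-di-tert-butyl-4-methylphenol (1.5 equiv), −78 °C → rt; 1 M HCl, 0 °C
Reagents that add atoms: none
Why: Proposed new method: the γ-carbon of dianion 7, its most basic and least delocalised site, should add to the unsubstituted exocyclic CH2 of the captodative acrylate 5 (Michael addition, first bond, the CH2–CH2 bond C5–C4) to give bis-enolate 8, and the hindered phenol, too weak an acid to quench the β-keto ester enolate, should then protonate only the dioxolanone enolate on the face away from the tert-butyl group, which sets the single new stereocentre (target C3, R) in the cis-dioxolanone 9. On warming, the β-keto ester enolate should attack the acylal-type lactone carbonyl (Dieckmann closure, second bond C1–C2, a 6-exo-trig acyl substitution that is 6-enolendo with respect to the keto enolate), the tetrahedral intermediate expelling a hemiacetal alkoxide that sheds pivalaldehyde, so that the auxiliary leaves tracelessly and the cyclic tricarbonyl compound is held as its stable enolate. The closest known reaction types are the consecutive Michael–Claisen synthesis of cyclohexane-1,3-diones from ketone enolates and acrylates, the γ-selective alkylations and conjugate additions of acetoacetate dianions, and the cis-selective radical additions and enolate reactions of this dioxolanone, in which attack and hydrogen transfer occur anti to the tert-butyl group. The step needs γ- over α-reactivity (secured by the dianion), conjugate over carbonyl addition without oligomerisation (favoured by the terminal CH2 acceptor, −78 °C and slow addition of 5 to an excess of 7), and facial control in the protonation (secured by the acetal centre and the bulky proton source). C3 should not epimerise after closure because the product is stored as its enolate until the acidic work-up.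

**Step 4**
Reactants: 10 methyl (5R)-2,5-dihydroxy-6-oxocyclohex-1-ene-1-carboxylate
Product: 11 methyl (1S,3R)-1,3-dihydroxy-2,6-dioxocyclohexane-1-carboxylate
Conditions: mCPBA (1.05 equiv), CH2Cl2, 0 °C
Reagents that add atoms: 3-chloroperoxybenzoic acid (mCPBA), OOC(=O)c1cccc(Cl)c1
Why: Peracid α-hydroxylation of an enolised β-dicarbonyl compound (oxygen transfer to the enol C=C) should be steered by hydrogen bonding of the peracid to the neighbouring secondary hydroxyl (hydroxyl-directed epoxidation), so that the new tertiary OH at C1 enters cis to the C3 oxygen.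

**Step 5**
Reactants: 11 methyl (1S,3R)-1,3-dihydroxy-2,6-dioxocyclohexane-1-carboxylate
Product: 12 methyl (1S,3R)-3-(benzoyloxy)-1-hydroxy-2,6-dioxocyclohexane-1-carboxylate
Conditions: BzCl (1.1 equiv), pyridine, CH2Cl2, −20 → 0 °C
Reagents that add atoms: benzoyl chloride, O=C(Cl)c1ccccc1
Why: Acylation of the only secondary hydroxyl (nucleophilic acyl substitution) should be selective because the tertiary hydroxyl, flanked by three carbonyl groups, is too hindered and too electron-poor to compete at low temperature.

**Step 6**
Reactants: 12 methyl (1S,3R)-3-(benzoyloxy)-1-hydroxy-2,6-dioxocyclohexane-1-carboxylate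
Product: 13 methyl (1S,2S,3R,6R)-3-(benzoyloxy)-1,2,6-trihydroxycyclohexane-1-carboxylate
Conditions: Me4NBH(OAc)3 (6 equiv), MeCN/AcOH 1:1, −30 → 0 °C; aqueous sodium potassium tartrate
Reagents that add atoms: none
Why: In this Saksena–Evans reduction the tertiary C1 hydroxyl should bind the acetoxyborohydride and deliver hydride to the same face of both flanking ketones (also the axial trajectory anti to the axial ester group), which sets C2 and C6 trans to the C1 hydroxyl in one event, while the acidic medium suppresses retro-aldol opening and leaves both esters intact.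

**Step 7**
Reactants: 13 methyl (1S,2S,3R,6R)-3-(benzoyloxy)-1,2,6-trihydroxycyclohexane-1-carboxylate
Product: 14 (1R,2S,3S,4R)-2,3,4-trihydroxy-3-(hydroxymethyl)cyclohexyl benzoate
Conditions: BH3·SMe2 (4 equiv), NaBH4 (5 mol %), THF, 0 °C → rt; MeOH quench
Reagents that add atoms: none
Why: In this hydroxyl-assisted borane reduction of an α-hydroxy ester the alkoxyborane formed at the α-hydroxyl should reduce the adjacent methyl ester through a five-membered transition state, whereas the remote benzoate should survive these neutral conditions, which also avoid acyl migration.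

**Step 8**
Reactants: 14 (1R,2S,3S,4R)-2,3,4-trihydroxy-3-(hydroxymethyl)cyclohexyl benzoate
Product: 15 [(1S,2S,3R,6R)-3-(benzoyloxy)-1,2,6-trihydroxycyclohexyl]methyl benzoate
Conditions: BzCl (1.05 equiv), 2,4,6-collidine, CH2Cl2, −40 → 0 °C
Reagents that add atoms: benzoyl chloride, O=C(Cl)c1ccccc1
Why: Kinetically controlled acylation with a limiting amount of acid chloride should take place at the primary hydroxyl, the least hindered of the four (the two secondary hydroxyls each adjoin the quaternary carbon and the fourth is tertiary).

**Compound list**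

1 | (R)-lactic acid, (2R)-2-hydroxypropanoic acid | C[C@@H](O)C(=O)O | starting material
2 | pivalaldehyde, 2,2-dimethylpropanal | CC(C)(C)C=O | starting material
3 | (2R,5R)-2-tert-butyl-5-methyl-1,3-dioxolan-4-one (cis) | CC(C)(C)[C@@H]1O[C@H](C)C(=O)O1 | intermediate
4 | (2S,5S)-5-bromo-2-tert-butyl-5-methyl-1,3-dioxolan-4-one (bromine trans to tert-butyl; the acetal descriptor changes only through the priority of bromine) | CC(C)(C)[C@@H]1O[C@@](C)(Br)C(=O)O1 | intermediate (not isolated)
5 | (2R)-2-tert-butyl-5-methylidene-1,3-dioxolan-4-one | CC(C)(C)[C@@H]1OC(=C)C(=O)O1 | intermediate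
6 | methyl acetoacetate, methyl 3-oxobutanoate | CC(=O)CC(=O)OC | starting material
7 | sodium lithium dianion of methyl acetoacetate | C=C([O-])C=C([O-])OC.[Na+].[Li+] | intermediate (not isolated)
8 | sodium lithium bis-enolate of methyl 5-[(2R)-2-tert-butyl-5-oxo-1,3-dioxolan-4-yl]-3-oxopentanoate (ring enolate and β-keto ester enolate) | CC(C)(C)[C@@H]1OC(CCC([O-])=CC(=O)OC)=C([O-])O1.[Na+].[Li+] | intermediate (not isolated)
9 | sodium enolate of methyl 5-[(2R,4R)-2-tert-butyl-5-oxo-1,3-dioxolan-4-yl]-3-oxopentanoate (cis-dioxolanone) | CC(C)(C)[C@@H]1O[C@H](CCC([O-])=CC(=O)OC)C(=O)O1.[Na+] | intermediate (not isolated)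
10 | methyl (5R)-2,5-dihydroxy-6-oxocyclohex-1-ene-1-carboxylate (enol form of methyl (3R)-3-hydroxy-2,6-dioxocyclohexane-1-carboxylate) | COC(=O)C1=C(O)CC[C@@H](O)C1=O | intermediate
11 | methyl (1S,3R)-1,3-dihydroxy-2,6-dioxocyclohexane-1-carboxylate | COC(=O)[C@]1(O)C(=O)CC[C@@H](O)C1=O | intermediate
12 | methyl (1S,3R)-3-(benzoyloxy)-1-hydroxy-2,6-dioxocyclohexane-1-carboxylate | COC(=O)[C@]1(O)C(=O)CC[C@@H](OC(=O)c2ccccc2)C1=O | intermediate
13 | methyl (1S,2S,3R,6R)-3-(benzoyloxy)-1,2,6-trihydroxycyclohexane-1-carboxylate | COC(=O)[C@]1(O)[C@H](O)CC[C@@H](OC(=O)c2ccccc2)[C@@H]1O | intermediate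
14 | (1R,2S,3S,4R)-2,3,4-trihydroxy-3-(hydroxymethyl)cyclohexyl benzoate | OC[C@]1(O)[C@H](O)CC[C@@H](OC(=O)c2ccccc2)[C@@H]1O | intermediate
15 | [(1S,2S,3R,6R)-3-(benzoyloxy)-1,2,6-trihydroxycyclohexyl]methyl benzoate | O=C(OC[C@]1(O)[C@H](O)CC[C@@H](OC(=O)c2ccccc2)[C@@H]1O)c1ccccc1 | target

**Step count and risks**

Total step count: 8. Longest linear sequence: 8 steps (1 → 15); methyl acetoacetate 6 enters at step 3.

Steps most likely to fail:

1. Step 3. The dianion may attack the lactone carbonyl instead of the methylene carbon, the acceptor may oligomerise anionically, the protonation may show incomplete facial control, or the ring closure may be slow. Fallback, from 6 (with 5), back at 9: methyl acetoacetate 6 would be brominated at the terminal carbon (Br2, CHCl3, 0 °C → rt, the HBr formed moving bromine from the 2- to the 4-position) to give methyl 4-bromo-3-oxobutanoate F1. Its α-keto radical (Bu3SnH added by syringe pump, AIBN cat., PhH, 80 °C, excess 5) would add to the methylene carbon of 5 in a Giese-type conjugate addition, and the adduct radical would take hydrogen from the tin hydride on the face opposite the tert-butyl group to give methyl 5-[(2R,4R)-2-tert-butyl-5-oxo-1,3-dioxolan-4-yl]-3-oxopentanoate F2, which would be isolated. NaH (1 equiv) in THF would then form enolate 9, whose Dieckmann closure leads to 10 as in the main route.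

2. Step 4. Oxygen transfer may show poor facial selectivity if the strongly hydrogen-bonded enol gives only weak hydroxyl direction, and the product may be over-oxidised by the peracid. Fallback, from 10, back at 12: 10 would first be benzoylated at the secondary hydroxyl (BzCl, pyridine, CH2Cl2; any enol benzoate is cleaved on work-up with aqueous NaHCO3) to give methyl (5R)-5-(benzoyloxy)-2-hydroxy-6-oxocyclohex-1-ene-1-carboxylate F3. Its potassium enolate (KN(SiMe3)2, THF, −78 °C) would then be hydroxylated with an enantiopure (camphorsulfonyl)oxaziridine, so that C1 is set by the reagent and not by the neighbouring hydroxyl; both enantiomers of the reagent are available and the matched one would be chosen by trial. The product is 12.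

3. Step 8. The secondary hydroxyls may compete in the acylation, or the C3 benzoate may migrate. Fallback, from 13, back at 15: the two secondary hydroxyls of 13 would be silylated (Et3SiCl, imidazole, DMF, the tertiary hydroxyl staying free) to give methyl (1S,2S,3R,6R)-3-(benzoyloxy)-1-hydroxy-2,6-bis[(triethylsilyl)oxy]cyclohexane-1-carboxylate F4. Hydroxyl-assisted reduction of the ester (BH3·SMe2, NaBH4 cat., THF) would give (1R,2S,3S,4R)-3-hydroxy-3-(hydroxymethyl)-2,4-bis[(triethylsilyl)oxy]cyclohexyl benzoate F5, in which only the primary hydroxyl can be acylated (BzCl, pyridine, CH2Cl2) to give [(1S,2S,3R,6R)-3-(benzoyloxy)-1-hydroxy-2,6-bis[(triethylsilyl)oxy]cyclohexyl]methyl benzoate F6. Acidic desilylation (HF·pyridine, THF, 0 °C), which does not move the benzoates, would give 15.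

**Further compounds**

F1 | step 3 | methyl 4-bromo-3-oxobutanoate | COC(=O)CC(=O)CBr
F2 | step 3 | methyl 5-[(2R,4R)-2-tert-butyl-5-oxo-1,3-dioxolan-4-yl]-3-oxopentanoate | CC(C)(C)[C@@H]1O[C@H](CCC(=O)CC(=O)OC)C(=O)O1
F3 | step 4 | methyl (5R)-5-(benzoyloxy)-2-hydroxy-6-oxocyclohex-1-ene-1-carboxylate | COC(=O)C1=C(O)CC[C@@H](OC(=O)c2ccccc2)C1=O
F4 | step 8 | methyl (1S,2S,3R,6R)-3-(benzoyloxy)-1-hydroxy-2,6-bis[(triethylsilyl)oxy]cyclohexane-1-carboxylate | COC(=O)[C@]1(O)[C@H](O[Si](CC)(CC)CC)CC[C@@H](OC(=O)c2ccccc2)[C@@H]1O[Si](CC)(CC)CC
F5 | step 8 | (1R,2S,3S,4R)-3-hydroxy-3-(hydroxymethyl)-2,4-bis[(triethylsilyl)oxy]cyclohexyl benzoate | OC[C@]1(O)[C@H](O[Si](CC)(CC)CC)CC[C@@H](OC(=O)c2ccccc2)[C@@H]1O[Si](CC)(CC)CC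
F6 | step 8 | [(1S,2S,3R,6R)-3-(benzoyloxy)-1-hydroxy-2,6-bis[(triethylsilyl)oxy]cyclohexyl]methyl benzoate | O=C(OC[C@]1(O)[C@H](O[Si](CC)(CC)CC)CC[C@@H](OC(=O)c2ccccc2)[C@@H]1O[Si](CC)(CC)CC)c1ccccc1
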